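If both conformers fed the target alike, target in percent of the total charge is blind to the mix, and that flat row is the zero of our scale. Here are the flasks, the earlier runs and the questions.

in all of them: starting material 0.30 M

|  | other conformer | remark | time |
|---|---|---|---|
| dawn | 0.12 M | run made earlier |  |
| noon | 0.41 M | run made earlier |  |
| ash | 0.200 M |  | 80 min |
| larch | 0.300 M |  | 80 min |
| maple | 0.500 M |  | 80 min |

- dawn (time / min: target / %, starting material / %): 3.00: 7.2, 63.9; 5.00: 10.0, 62.0; 8.00: 15.5, 56.8; 15.0: 25.1, 43.5; 25.0: 34.9, 32.0; 40.0: 47.2, 20.7
- noon (time / min: target / %, starting material / %): 3.00: 3.2, 39.3; 5.00: 5.3, 36.3; 8.00: 11.0, 33.5; 15.0: 13.9, 27.9; 25.0: 22.8, 18.2; 40.0: 26.9, 12.3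

(each reading ± 1 percentage point)

1. amount of target at the end, in percent of the starting material and other conformer together charged for ash, larch, maple, in this order
2. the course of these numbers from the first flask to the last (rises, then falls / hardly changes / falls all the way / falls, then rises / rises all the way)

- the numbers in the tables scatter by 1 percentage point (one standard deviation)
- "hardly changes" means that all values lie within two and a half points (for a concentration: within two and a half percent of the largest)

The readings leave that zero and at first look odd. At 40.0 min the dawn run shows 47.2 % target and the noon run 26.9 %, although both started from 0.30 M of starting material and the noon run held more other conformer. Converted to concentration, the gap closes: [target] reads 0.198 M at dawn and 0.191 M at noon, equal within the scatter. The extra other conformer therefore added no target that we can read, and it enlarged the denominator.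

For ash, 60.0 % of the charge is starting material. This starting-material share, charged [starting material] over charged [starting material] plus [other conformer], is the quantity we carry. For maple it is 37.5 %. Our own reckoning commits to a row that falls in proportion to the share, with larch at 0.833 of ash and maple at 0.625 of ash.

The forecast gives 50 %, 41.7 % and 31.3 %, a course that falls all the way. Its ground is this: “The percentage falls purely through the larger denominator”.

The flasks give 47.5 %, 39.8 % and 30.3 %, a course that falls all the way.

    starting material ⇌ other conformer (K = 1.40, k = 7.40 × 10⁻⁶ /s)
    starting material → target (k = 5.00 × 10⁻⁴ /s)
    other conformer → isomer of the product (k = 0.00290 /s)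
    target ⇌ isomer of the product (K = 11.0, k = 4.40 × 10⁻⁵ /s)
    2 other conformer → self-condensation product (k = 4.10 × 10⁻⁴ /M/s)

Divided by its share, ash turns 0.792 of its starting material into target at the end, and that factor times the share of maple predicts 29.7 % against the 30.3 % found there. The main reason that maple stands at this figure is the hour of the reading: at 80.0 min maple holds 30.3 % target, at 800 min it holds 11.2 %, a drop of 19 percentage points.

Readings and results stem from a simulated flask on assumed constants; the scatter is artificial.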